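The route rests on disconnecting the bond between the cyclopentene sp2 carbon and the quaternary carbon common to the cyclopentane, the δ-lactone and the seven-membered ring. An intramolecular reductive Heck reaction of a cyclopentenyl iodide with a tetrasubstituted enol δ-lactone forms this bond, closes the seven-membered ring and sets both δ-lactone fusion stereocentres in one operation. It exploits the fact that the quaternary carbon and the neighbouring O–CH carbon can be masked as a strained C=C in the two-carbon bridge of the 2-azabicyclo[3.2.1]octane. The precursor is this bridged lactam, already fused to the pyrrolidine γ-lactone and carrying the iodocyclopentenylethyl chain and the enol lactone.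

Key step: step 23

Remark: in the names the bridged core is numbered as 2-azabicyclo[3.2.1]octane (C-1 nitrogen-bearing bridgehead, N-2, C-3, C-4, C-5 second bridgehead, C-6, C-7, C-8 one-carbon bridge); exo is the face of C-8, endo the face of the N-2/C-3/C-4 bridge; isomer mixtures at centres or double bonds that are destroyed later are drawn as one isomer.

Step 1
Reactants: 1 cyclopent-2-en-1-one
Product: 2 2-iodocyclopent-2-en-1-one
Conditions: I2, pyridine, CH2Cl2, 0 °C to rt
Reagents that add atoms: iodine, II
Why: α-Iodination of the enone by pyridine-mediated addition–iodination–elimination (Baylis–Hillman-type sequence) should give the 2-iodo enone, and no stereocentre is formed.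

Step 2
Reactants: 2 2-iodocyclopent-2-en-1-one
Product: 3 (R)-2-iodocyclopent-2-en-1-ol
Conditions: (S)-2-methyl-CBS-oxazaborolidine (20 mol %), BH3·SMe2, THF, −20 °C; MeOH
Reagents that add atoms: none
Why: Corey–Bakshi–Shibata reduction, in which the oxazaborolidine–borane complex binds the ketone with the iodoalkene as the large group and delivers hydride to one face, should set the (R)-carbinol centre.

Step 3
Reactants: 3 (R)-2-iodocyclopent-2-en-1-ol
Product: 4 ethyl [(1R)-2-iodocyclopent-2-en-1-yl]acetate
Conditions: MeC(OEt)3, EtCO2H (cat.), 140 °C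
Reagents that add atoms: triethyl orthoacetate, CCOC(C)(OCC)OCC
Why: Johnson–Claisen rearrangement through the chair-like ketene acetal transfers the carbinol chirality suprafacially to the new C–C bond (same ring face as the departing oxygen) and shifts the double bond so that the alkenyl iodide is kept, which sets the (R)-ring centre.

Step 4
Reactants: 4 ethyl [(1R)-2-iodocyclopent-2-en-1-yl]acetate
Product: 5 [(1R)-2-iodocyclopent-2-en-1-yl]acetaldehyde
Conditions: iBu2AlH, CH2Cl2, −78 °C; aq. Rochelle salt
Reagents that add atoms: none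
Why: Partial ester reduction stops at the tetrahedral aluminium hemiacetal at low temperature and gives the aldehyde on work-up, the β-stereocentre not being enolisable.

Step 5
Reactants: 6 2-methylidenepropane-1,3-diol
Product: 7 2-[(tert-butyldiphenylsilyloxy)methyl]prop-2-en-1-ol
Conditions: NaH (1 equiv), THF, 0 °C; tBuPh2SiCl
Reagents that add atoms: tert-butyl(chloro)diphenylsilane, CC(C)(C)[Si](Cl)(c1ccccc1)c1ccccc1
Why: O-Silylation of the symmetric diol through its monosodium alkoxide should give the mono-ether, and no stereocentre is formed.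

Step 6
Reactants: 7 2-[(tert-butyldiphenylsilyloxy)methyl]prop-2-en-1-ol
Product: 8 tert-butyl{[2-(bromomethyl)prop-2-en-1-yl]oxy}diphenylsilane
Conditions: CBr4, PPh3, CH2Cl2, 0 °C
Reagents that add atoms: tetrabromomethane, BrC(Br)(Br)Br
Why: Appel bromination converts the allylic alcohol into the bromide under neutral conditions that leave the silyl ether untouched.

Step 7
Reactants: 9 prop-2-yn-1-ol
Product: 10 (Z)-3-iodo-2-methylprop-2-en-1-ol
Conditions: MeMgBr (2.5 equiv), CuI (10 mol %), THF, −10 °C to rt; then I2, −78 °C to rt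
Reagents that add atoms: methylmagnesium bromide, C[Mg]Br; iodine, II
Why: Copper-catalysed anti-carbomagnesiation of the propargylic alkoxide places methyl on the internal carbon and the chelated magnesium cis to CH2O, so iodinolysis gives the (Z)-iodoalkene.

Step 8
Reactants: 10 (Z)-3-iodo-2-methylprop-2-en-1-ol
Product: 11 (Z)-3-iodo-2-methylprop-2-enal
Conditions: MnO2, CH2Cl2, rt
Reagents that add atoms: none
Why: Allylic oxidation with MnO2 gives the enal without touching the alkenyl iodide or its geometry.

Step 9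
Reactants: 12 methyl isocyanoacetate; 8 tert-butyl{[2-(bromomethyl)prop-2-en-1-yl]oxy}diphenylsilane
Product: 13 methyl 4-[(tert-butyldiphenylsilyloxy)methyl]-2-isocyanopent-4-enoate (racemic)
Conditions: K2CO3, Bu4NHSO4 (cat.), MeCN, rt (12 in excess)
Reagents that add atoms: none
Why: C-Alkylation (SN2) of the isocyanoacetate enolate under phase-transfer conditions gives the mono-alkylated isocyanide, whose acidic stereocentre is reset in step 10.

Step 10
Reactants: 13 methyl 4-[(tert-butyldiphenylsilyloxy)methyl]-2-isocyanopent-4-enoate; 11 (Z)-3-iodo-2-methylprop-2-enal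
Product: 14 methyl (4R,5S)-4-{2-[(tert-butyldiphenylsilyloxy)methyl]prop-2-en-1-yl}-5-[(1Z)-1-iodoprop-1-en-2-yl]-4,5-dihydro-1,3-oxazole-4-carboxylate
Conditions: [Au(CNC6H11)2]BF4 (1 mol %), (S)-N-methyl-N-[2-(morpholin-4-yl)ethyl]-1-[(R)-1',2-bis(diphenylphosphino)ferrocenyl]ethylamine (1.1 mol %), CH2Cl2, rt
Reagents that add atoms: none
Why: In the Ito–Hayashi aldol reaction the monovalent gold complex binds the isocyanide while the aminoethyl arm of the ligand guides the enolate onto one aldehyde face, which should give the trans-oxazoline and set the quaternary amino carbon (4R) and the O–CH carbon (5S) together.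

Step 11
Reactants: 14 the oxazoline methyl ester
Product: 15 (4R,5S)-4-{2-[(tert-butyldiphenylsilyloxy)methyl]prop-2-en-1-yl}-5-[(1Z)-1-iodoprop-1-en-2-yl]-N-methoxy-N-methyl-4,5-dihydro-1,3-oxazole-4-carboxamide
Conditions: MeNH(OMe)·HCl, AlMe3, CH2Cl2, 0 to 40 °C; aq. Rochelle salt
Reagents that add atoms: N,O-dimethylhydroxylamine hydrochloride, CNOC.Cl
Why: Weinreb aminolysis by the dimethylaluminium amide converts the hindered ester into the N-methoxy-N-methyl amide without touching the oxazoline or the stereocentres.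

Step 12
Reactants: 15 the oxazoline Weinreb amide
Product: 16 1-[(4R,5S)-4-{2-[(tert-butyldiphenylsilyloxy)methyl]prop-2-en-1-yl}-5-[(1Z)-1-iodoprop-1-en-2-yl]-4,5-dihydro-1,3-oxazol-4-yl]prop-2-en-1-one
Conditions: CH2=CHMgBr, THF, −78 to 0 °C; cold aq. NH4Cl
Reagents that add atoms: vinylmagnesium bromide, C=C[Mg]Br
Why: Weinreb ketone synthesis, in which the chelated tetrahedral magnesium adduct survives until the quench so that the Grignard reagent adds only once and gives the vinyl ketone.

Step 13
Reactants: 16 the oxazoline vinyl ketone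
Product: 17 (4S,5R)-8-[(tert-butyldiphenylsilyloxy)methyl]-4-[(1Z)-1-iodoprop-1-en-2-yl]-3-oxa-1-azaspiro[4.4]nona-1,7-dien-6-one
Conditions: second-generation Grubbs catalyst (5 mol %), toluene, 80 °C
Reagents that add atoms: none
Why: Ring-closing metathesis between the vinyl ketone and the 1,1-disubstituted alkene forms the cyclopentenone with loss of ethene, the trisubstituted iodoalkene being too hindered to take part.

Step 14
Reactants: 17 the spiro oxazoline enone
Product: 19 N-{(1R)-4-[(tert-butyldiphenylsilyloxy)methyl]-1-[(1S,2Z)-1-hydroxy-3-iodo-2-methylprop-2-en-1-yl]-2-oxocyclopent-3-en-1-yl}-N-[(trimethylsilyl)methyl]formamide, via N-silylmethyl oxazolinium triflate 18 (not isolated)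
Conditions: Me3SiCH2OTf, CH2Cl2, 0 °C to rt; then aq. NaHCO3, THF
Reagents that add atoms: (trimethylsilyl)methyl trifluoromethanesulfonate, C[Si](C)(C)COS(=O)(=O)C(F)(F)F; water, O
Why: N-Alkylation of the oxazoline gives an oxazolinium ion that hydroxide attacks at C-2, and collapse of the tetrahedral intermediate with C–O cleavage (basic hydrolysis of an imidate salt) frees the alcohol and leaves nitrogen masked as the formamide without touching a stereocentre.

Step 15
Reactants: 19 the N-formyl iodo alcohol
Product: 20 N-{(1R)-4-[(tert-butyldiphenylsilyloxy)methyl]-1-[(2S)-3-methyl-5-oxo-2,5-dihydrofuran-2-yl]-2-oxocyclopent-3-en-1-yl}-N-[(trimethylsilyl)methyl]formamide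
Conditions: PdCl2(PPh3)2 (5 mol %), CO (1 atm), K2CO3, THF, 50 °C
Reagents that add atoms: carbon monoxide, [C-]#[O+]
Why: Carbonylative lactonisation, in which oxidative addition of the (Z)-alkenyl iodide to zerovalent palladium, CO insertion and capture of the acylpalladium by the cis-placed hydroxyl close the butenolide while the formamide keeps nitrogen from competing.

Step 16
Reactants: 20 the N-formyl butenolide
Product: 21 (5S)-5-[(1R)-4-[(tert-butyldiphenylsilyloxy)methyl]-2-oxo-1-{[(trimethylsilyl)methyl]amino}cyclopent-3-en-1-yl]-4-methylfuran-2(5H)-one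
Conditions: HCl (1.25 M in MeOH), 45 °C; aq. NaHCO3
Reagents that add atoms: none
Why: Acid-catalysed methanolysis removes the formyl group as methyl formate and leaves the butenolide, the C–Si bond and the silyl ether intact.

Step 17
Reactants: 21 the α-silylamine butenolide
Product: 22 spiro pyrrolidine–γ-lactone enone: cis-fused 3a-methylhexahydro-2H-furo[2,3-c]pyrrol-2-one (N–H free) whose C-6 is the spiro carbon C-1 of 4-[(tert-butyldiphenylsilyloxy)methyl]cyclopent-3-en-2-one, lactone oxygen and enone carbonyl on the same face of the pyrrolidine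
Conditions: Ir[dF(CF3)ppy]2(dtbbpy)PF6 (1 mol %), MeCN/MeOH, blue LEDs, rt
Reagents that add atoms: none
Why: Photoredox desilylative radical cyclisation, in which single-electron oxidation of the α-silylamine and loss of silicon give an aminomethyl radical that adds 5-exo-trig to the butenolide β-carbon (closure onto the enone would give a strained 2-azanorbornane), and the cis fusion demanded by the two five-membered rings sets the methyl-bearing quaternary centre.

Step 18
Reactants: 22 the spiro pyrrolidine–γ-lactone enone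
Product: 23 N-[(diethoxyphosphoryl)acetyl] derivative of 22
Conditions: (EtO)2P(O)CH2CO2H, DCC, DMAP (cat.), CH2Cl2, 0 °C to rt
Reagents that add atoms: (diethoxyphosphoryl)acetic acid, OC(=O)CP(=O)(OCC)OCC
Why: Carbodiimide amide coupling acylates the secondary amine to the tertiary phosphonoacetamide needed for the cyclisation.

Step 19
Reactants: 23 the phosphonoacetamide; 5 [(1R)-2-iodocyclopent-2-en-1-yl]acetaldehyde
Product: 25 4-alkylidene lactam: 2-azabicyclo[3.2.1]octane-3,7-dione with N-2/C-1 fused to the pyrrolidine–γ-lactone of 22, CH2OSi(tBu)Ph2 at C-5 and a (Z)-2-[(1R)-2-iodocyclopent-2-en-1-yl]ethylidene group at C-4, via lactam phosphonate 24 (not isolated)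
Conditions: LiCl, DBU, MeCN, rt; then 5, 0 °C to rt
Reagents that add atoms: none
Why: Intramolecular Michael addition (6-exo-trig) of the phosphonate-stabilised carbanion, which can reach the enone β-carbon only on the nitrogen face and so sets the quaternary bridgehead C-5, followed by Horner–Wadsworth–Emmons olefination of the α-phosphono lactam with the aldehyde.

Step 20
Reactants: 25 the 4-alkylidene lactam
Product: 26 (4S)-4-{2-[(1S)-2-iodocyclopent-2-en-1-yl]ethyl} lactam ketone (25 with the exocyclic C=C reduced, H-4 exo)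
Conditions: Cu(OAc)2 (5 mol %), 1,2-bis(diphenylphosphino)benzene (5 mol %), (EtO)2MeSiH, tBuOH, toluene, rt
Reagents that add atoms: none
Why: Copper hydride conjugate reduction of the unsaturated lactam gives a ketene aminal that is protonated on the exo face (as electrophiles attack bicyclo[3.2.1]octan-3-one enolates), which places the chain equatorial and sets C-4.

Step 21
Reactants: 26 the lactam ketone
Product: 28 6-(3-tert-butoxy-3-oxopropyl) derivative of 26 (chain exo drawn), via trimethylsilyl enol ether 27 (not isolated)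
Conditions: Me3SiOTf, Et3N, CH2Cl2, 0 °C; evaporate; then tert-butyl acrylate, (Me2N)3S(Me3SiF2) (10 mol %), THF, −78 to 0 °C; aq. NH4Cl
Reagents that add atoms: tert-butyl acrylate, C=CC(=O)OC(C)(C)C
Why: Soft enolisation can occur only towards C-6 (C-1 is quaternary and the ketone is silylated far faster than lactone or lactam), and the fluoride-catalysed Mukaiyama–Michael addition of the silyl enol ether installs the propanoate chain at a centre that is planarised again in step 22.

Step 22
Reactants: 28 the keto tert-butyl ester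
Product: 30 enol δ-lactone: 3,4-dihydro-2H-pyran-2-one fused at its 5,6-bond to C-6=C-7 of the core (ring oxygen on C-7), via keto acid 29 (not isolated)
Conditions: CF3CO2H, CH2Cl2, rt; evaporate; then Ac2O, NaOAc, 100 °C
Reagents that add atoms: none
Why: Acidolysis of the tert-butyl ester and enol lactonisation of the δ-keto acid with acetic anhydride, where enolisation is possible only towards C-6, give the tetrasubstituted enol lactone.

Step 23
Reactants: 30 the enol δ-lactone alkenyl iodide
Product: 31 heptacyclic lactam bis-lactone silyl ether (33 with C-3 as lactam C=O and the hydroxymethyl as its tert-butyldiphenylsilyl ether, all eight stereocentres as in 33)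
Conditions: Pd(OAc)2 (10 mol %), P(2-furyl)3 (20 mol %), HCO2Na, Bu4NCl, DMF, 80 °C
Reagents that add atoms: none
Why: Proposed new method: zerovalent palladium inserts into the alkenyl C–I bond, the alkenylpalladium adds syn across the strained tetrasubstituted enol-lactone C=C (new C–C bond to the non-oxygenated carbon C-6, palladium on C-7), and the tertiary α-acyloxyalkylpalladium, which has no β-hydrogen and cannot lose the β-amide without forming a bridgehead alkene, is intercepted by formate and reductively eliminates C–H; the closest known reaction type is the intramolecular reductive Heck reaction (hydroarylation) of norbornene-type and tetrasubstituted alkenes that forms quaternary centres. The seven-membered ring closes 7-exo-trig. The quaternary centre C-6 is fixed by the tether from C-4, which reaches only the endo face, and the O–CH centre C-7 is fixed by the syn addition, so hydrogen enters endo and the lactone oxygen stays exo (cis-fused δ-lactone), an outcome that hydride reduction of the corresponding ketone from its open exo face would not give. The step needs insertion to be faster than formate reduction of the alkenylpalladium, which ring strain of the alkene, its enforced proximity and the lightly ligated chloride-stabilised catalyst should secure.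

Step 24
Reactants: 31 the heptacyclic lactam
Product: 32 tert-butyldiphenylsilyl ether of 33
Conditions: [IrCl(coe)2]2 (2 mol %), Et2SiH2, CH2Cl2, rt
Reagents that add atoms: none
Why: Iridium-catalysed hydrosilylation reduces the tertiary lactam through the N,O-silyl acetal and iminium ion to the amine while lactones do not react, and no stereocentre changes.

Step 25
Reactants: 32 the silyl ether
Product: 33 target CNP0247797.1
Conditions: HF·pyridine, THF, 0 °C to rt
Reagents that add atoms: none
Why: Fluoride-mediated cleavage of the silyl ether, driven by the strong Si–F bond, releases the primary alcohol and gives the target.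

Compound list
1 | cyclopent-2-en-1-one | O=C1C=CCC1 | starting material
2 | 2-iodocyclopent-2-en-1-one | O=C1C(I)=CCC1 | intermediate
3 | (R)-2-iodocyclopent-2-en-1-ol | O[C@@H]1CCC=C1I | intermediate
4 | ethyl [(1R)-2-iodocyclopent-2-en-1-yl]acetate | CCOC(=O)C[C@H]1CCC=C1I | intermediate
5 | [(1R)-2-iodocyclopent-2-en-1-yl]acetaldehyde | O=CC[C@H]1CCC=C1I | intermediate
6 | 2-methylidenepropane-1,3-diol | C=C(CO)CO | starting material
7 | 2-[(tert-butyldiphenylsilyloxy)methyl]prop-2-en-1-ol | C=C(CO)CO[Si](c1ccccc1)(c1ccccc1)C(C)(C)C | intermediate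
8 | tert-butyl{[2-(bromomethyl)prop-2-en-1-yl]oxy}diphenylsilane | C=C(CBr)CO[Si](c1ccccc1)(c1ccccc1)C(C)(C)C | intermediate
9 | prop-2-yn-1-ol | C#CCO | starting material
10 | (Z)-3-iodo-2-methylprop-2-en-1-ol | OC/C(C)=C\I | intermediate
11 | (Z)-3-iodo-2-methylprop-2-enal | O=C/C(C)=C\I | intermediate
12 | methyl isocyanoacetate | [C-]#[N+]CC(=O)OC | starting material
13 | methyl 4-[(tert-butyldiphenylsilyloxy)methyl]-2-isocyanopent-4-enoate (racemic) | [C-]#[N+]C(CC(=C)CO[Si](c1ccccc1)(c1ccccc1)C(C)(C)C)C(=O)OC | intermediate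
14 | methyl (4R,5S)-4-{2-[(tert-butyldiphenylsilyloxy)methyl]prop-2-en-1-yl}-5-[(1Z)-1-iodoprop-1-en-2-yl]-4,5-dihydro-1,3-oxazole-4-carboxylate | O1[C@@H](/C(C)=C\I)[C@](C(=O)OC)(N=C1)CC(=C)CO[Si](c2ccccc2)(c3ccccc3)C(C)(C)C | intermediate
15 | N-methoxy-N-methyl amide corresponding to 14 | O1[C@@H](/C(C)=C\I)[C@](C(=O)N(C)OC)(N=C1)CC(=C)CO[Si](c2ccccc2)(c3ccccc3)C(C)(C)C | intermediate
16 | vinyl ketone corresponding to 14 (4-acryloyl oxazoline) | O1[C@@H](/C(C)=C\I)[C@](C(=O)C=C)(N=C1)CC(=C)CO[Si](c2ccccc2)(c3ccccc3)C(C)(C)C | intermediate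
17 | (4S,5R)-8-[(tert-butyldiphenylsilyloxy)methyl]-4-[(1Z)-1-iodoprop-1-en-2-yl]-3-oxa-1-azaspiro[4.4]nona-1,7-dien-6-one | O1[C@@H](/C(C)=C\I)[C@]2(C(=O)C=C(CO[Si](c3ccccc3)(c4ccccc4)C(C)(C)C)C2)N=C1 | intermediate
18 | 1-[(trimethylsilyl)methyl]oxazolinium triflate of 17 | O1[C@@H](/C(C)=C\I)[C@]2(C(=O)C=C(CO[Si](c3ccccc3)(c4ccccc4)C(C)(C)C)C2)[N+](C[Si](C)(C)C)=C1.[O-]S(=O)(=O)C(F)(F)F | intermediate
19 | N-formyl-N-[(trimethylsilyl)methyl] amino alcohol (free (1S)-carbinol, (Z)-iodoalkene, cyclopentenone) | O[C@@H](/C(C)=C\I)[C@]2(C(=O)C=C(CO[Si](c3ccccc3)(c4ccccc4)C(C)(C)C)C2)N(C=O)C[Si](C)(C)C | intermediate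
20 | N-formyl-N-[(trimethylsilyl)methyl] amino butenolide | O1C(=O)C=C(C)[C@H]1[C@]2(C(=O)C=C(CO[Si](c3ccccc3)(c4ccccc4)C(C)(C)C)C2)N(C=O)C[Si](C)(C)C | intermediate
21 | (5S)-5-[(1R)-4-[(tert-butyldiphenylsilyloxy)methyl]-2-oxo-1-{[(trimethylsilyl)methyl]amino}cyclopent-3-en-1-yl]-4-methylfuran-2(5H)-one | O1C(=O)C=C(C)[C@H]1[C@]2(C(=O)C=C(CO[Si](c3ccccc3)(c4ccccc4)C(C)(C)C)C2)NC[Si](C)(C)C | intermediate
22 | spiro pyrrolidine–γ-lactone enone (cis-fused lactone, N–H) | C[C@@]12CC(=O)O[C@@H]1[C@]3(C(=O)C=C(CO[Si](c4ccccc4)(c5ccccc5)C(C)(C)C)C3)NC2 | intermediate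
23 | N-[(diethoxyphosphoryl)acetyl] derivative of 22 | C[C@@]12CC(=O)O[C@@H]1[C@]3(C(=O)C=C(CO[Si](c4ccccc4)(c5ccccc5)C(C)(C)C)C3)N(C2)C(=O)CP(=O)(OCC)OCC | intermediate
24 | 4-(diethoxyphosphoryl) bridged lactam ketone (C-4 epimers) | C[C@@]12CC(=O)O[C@@H]1[C@]13C[C@](CO[Si](c4ccccc4)(c5ccccc5)C(C)(C)C)(CC1=O)C(P(=O)(OCC)OCC)C(=O)N3C2 | intermediate
25 | 4-[(Z)-2-[(1R)-2-iodocyclopent-2-en-1-yl]ethylidene] bridged lactam ketone | C[C@@]12CC(=O)O[C@@H]1[C@]13C[C@](CO[Si](c4ccccc4)(c5ccccc5)C(C)(C)C)(CC1=O)/C(=C/C[C@H]6CCC=C6I)C(=O)N3C2 | intermediate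
26 | (4S)-4-{2-[(1S)-2-iodocyclopent-2-en-1-yl]ethyl} bridged lactam ketone | C[C@@]12CC(=O)O[C@@H]1[C@]13C[C@](CO[Si](c4ccccc4)(c5ccccc5)C(C)(C)C)(CC1=O)[C@H](CC[C@H]6CCC=C6I)C(=O)N3C2 | intermediate
27 | 7-(trimethylsilyloxy)-6-ene (silyl enol ether) of 26 | C[C@@]12CC(=O)O[C@@H]1[C@]13C[C@](CO[Si](c4ccccc4)(c5ccccc5)C(C)(C)C)(C=C1O[Si](C)(C)C)[C@H](CC[C@H]6CCC=C6I)C(=O)N3C2 | intermediate
28 | 6-(3-tert-butoxy-3-oxopropyl) derivative of 26 | C[C@@]12CC(=O)O[C@@H]1[C@]13C[C@](CO[Si](c4ccccc4)(c5ccccc5)C(C)(C)C)([C@H](CCC(=O)OC(C)(C)C)C1=O)[C@H](CC[C@H]6CCC=C6I)C(=O)N3C2 | intermediate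
29 | 6-(2-carboxyethyl) derivative of 26 | C[C@@]12CC(=O)O[C@@H]1[C@]13C[C@](CO[Si](c4ccccc4)(c5ccccc5)C(C)(C)C)([C@H](CCC(=O)O)C1=O)[C@H](CC[C@H]6CCC=C6I)C(=O)N3C2 | intermediate
30 | enol δ-lactone across C-6=C-7 carrying the iodocyclopentenylethyl chain | C[C@@]12CC(=O)O[C@@H]1[C@]13C[C@](CO[Si](c4ccccc4)(c5ccccc5)C(C)(C)C)(C7=C1OC(=O)CC7)[C@H](CC[C@H]6CCC=C6I)C(=O)N3C2 | intermediate
31 | heptacyclic lactam bis-lactone silyl ether | C[C@@]12CC(=O)O[C@@H]1[C@]13C[C@@]4(CO[Si](c6ccccc6)(c7ccccc7)C(C)(C)C)[C@H](CC[C@H]5CCC=C5[C@]45CCC(=O)O[C@H]15)C(=O)N3C2 | intermediate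
32 | tert-butyldiphenylsilyl ether of 33 | C[C@@]12CC(=O)O[C@@H]1[C@]13C[C@@]4(CO[Si](c6ccccc6)(c7ccccc7)C(C)(C)C)[C@H](CC[C@H]5CCC=C5[C@]45CCC(=O)O[C@H]15)CN3C2 | intermediate
33 | CNP0247797.1 | C[C@@]12CC(=O)O[C@@H]1[C@]13C[C@@]4(CO)[C@H](CC[C@H]5CCC=C5[C@]45CCC(=O)O[C@H]15)CN3C2 | target

Total step count: 25. Longest linear sequence: 19 steps (6 to 33 through steps 5, 6 and 9–25).

Steps most likely to fail

Step 23 (Proposed new method). The alkenylpalladium may be reduced by formate before it inserts into the hindered enol-lactone double bond, or the enol lactone may be cleaved by acyl transfer before cyclisation. The fallback sets out from 28 and comes back at 31. Palladium-catalysed intramolecular α-alkenylation of the ketone enolate (Pd(PPh3)4, PhOK, THF, 70 °C) would close the seven-membered ring and give the seven-ring ketone tert-butyl ester F1. NaBH4, attacking the open exo face, would give the endo-alcohol F2, and CF3CO2H the hydroxy acid F3. Mitsunobu lactonisation (PPh3, diisopropyl azodicarboxylate) would then close the δ-lactone with inversion at the carbinol carbon to give 31.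

Step 19. Conjugate addition to the β,β-disubstituted enone may be slow and reversible, so that γ-deprotonation of the enone or aldehyde self-condensation takes over. The fallback sets out from 22 and comes back at 26. Acylation with 2-bromoacryloyl chloride would give the bromoacrylamide F4. A tin hydride-mediated 6-exo alkenyl-radical cyclisation onto the enone (Bu3SnH, AIBN) would give the α-methylene lactam F5. Photoredox decarboxylative Giese addition of [(1R)-2-iodocyclopent-2-en-1-yl]acetic acid F6 (from 4 with LiOH), followed by exo protonation, would give 26.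

Step 10. Facial or simple diastereoselection may be poor when the quaternary centre is formed from the α-branched isocyanide. The fallback sets out from 13 and comes back at 14. The aldol reaction would be run with an achiral catalyst (AgOAc, Et3N) to give the racemic trans-oxazoline, and the enantiomers separated by preparative chromatography on a chiral stationary phase. The unwanted enantiomer, methyl (4S,5R)-oxazoline F7, would be discarded.

Further compounds
F1 | step 23 | seven-ring ketone tert-butyl ester (C-6 quaternary, C-7 ketone) | C[C@@]12CC(=O)O[C@@H]1[C@]13C[C@@]4(CO[Si](c6ccccc6)(c7ccccc7)C(C)(C)C)[C@H](CC[C@H]5CCC=C5[C@@]4(CCC(=O)OC(C)(C)C)C1=O)C(=O)N3C2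
F2 | step 23 | 7-endo-alcohol tert-butyl ester | C[C@@]12CC(=O)O[C@@H]1[C@]13C[C@@]4(CO[Si](c6ccccc6)(c7ccccc7)C(C)(C)C)[C@H](CC[C@H]5CCC=C5[C@@]4(CCC(=O)OC(C)(C)C)[C@H]1O)C(=O)N3C2
F3 | step 23 | 7-endo-hydroxy acid | C[C@@]12CC(=O)O[C@@H]1[C@]13C[C@@]4(CO[Si](c6ccccc6)(c7ccccc7)C(C)(C)C)[C@H](CC[C@H]5CCC=C5[C@@]4(CCC(=O)O)[C@H]1O)C(=O)N3C2
F4 | step 19 | N-(2-bromoacryloyl) derivative of 22 | C[C@@]12CC(=O)O[C@@H]1[C@]3(C(=O)C=C(CO[Si](c4ccccc4)(c5ccccc5)C(C)(C)C)C3)N(C2)C(=O)C(Br)=C
F5 | step 19 | 4-methylidene bridged lactam ketone | C[C@@]12CC(=O)O[C@@H]1[C@]13C[C@](CO[Si](c4ccccc4)(c5ccccc5)C(C)(C)C)(CC1=O)C(=C)C(=O)N3C2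
F6 | step 19 | [(1R)-2-iodocyclopent-2-en-1-yl]acetic acid | OC(=O)C[C@H]1CCC=C1I
F7 | step 10 | methyl (4S,5R)-oxazoline, enantiomer of 14 | O1[C@H](/C(C)=C\I)[C@@](C(=O)OC)(N=C1)CC(=C)CO[Si](c2ccccc2)(c3ccccc3)C(C)(C)C
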